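**Conventions.** Ring C is O1, C2, C3, C4, C4a, C8a. Ring A is the benzo ring C4a–C8a. Ring B is the aryl group on C2. Ring D is the phenol ring on C3, which carries the flavone para to its hydroxyl. Compounds 1–16 are numbered as they appear in the steps and are listed after step 13.

## Analysis of the target

Target 16 is a biflavonoid: a 5,7-dihydroxyflavanone (rings A, C and B) whose C3 is bonded to ring D, the 4-hydroxyphenyl ring of a 5,7-dihydroxyflavone, at the carbon ortho to the ring D hydroxyl. It has two adjacent stereocentres, C2 (R) and C3 (S), with the aryl groups on C2 and C3 trans. C3 is benzylic and α to the C4 ketone, so it is configurationally labile and should settle trans under thermodynamic control, which means that only C2 has to be set absolutely. Six phenols must be masked and released together, and the pyranone of the flavone half opens with hydroxide or alkoxide. Ring C can open by β-elimination of the O1 phenoxide from the C4 enolate, which would racemise C2, and the C2–O1 bond is a benzylic ether exposed to acid and to hydrogenolysis; the ring D hydroxyl also sits next to C3 and can add to the C4 ketone under acid. The hard part is the C2–C3 bond, which joins two carbons that each carry an aryl group, together with the sp3–sp2 bond from C3 to ring D, the only link between the two flavonoid halves. The strategy rests on one feature: C2 carries O1 and the electron-rich ring B, so a C2–H bond is doubly activated, and ring A has two equivalent oxygens ortho to C4a (O1 and the C5 oxygen). A carbene at C3 can therefore insert into an O-benzylic C–H bond of a ring A ether, forming C2–C3 and closing ring C in one step.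

## Retrosynthetic reasoning

**16 from 15.** Seven benzylic C–O bonds are cut last, by hydrogenolysis. All ring A, ring B and flavone phenols stay as benzyl-type ethers until then, because the free hexaphenol is the form most prone to ring opening at C2. The final step is neutral and leaves only volatile or easily removed arenes.

**15 from 14.** The ring D oxygen is disconnected separately as a triisopropylsilyl ether. A benzyl-type ether here would offer the C3 carbene a benzylic C–H bond through a five-membered transition state, the most favoured insertion of all. A carbonate or ester would be open to acyl transfer to the neighbouring enolate during steps 8 and 9 and could trap the carbene through its carbonyl oxygen. The silyl ether has no C–H bond within easy reach, tolerates the weak inorganic base of step 8 and the amidine base of step 9, and leaves with buffered fluoride.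

**14 from 13.** Only the C3 configuration changes. The insertion is expected to give the 2,3-cis isomer, so C3 is corrected by enolisation. This costs nothing in stereochemical terms because C2 carries the absolute information.

**13 from 12.** The C2–C3 bond is cut. This is the one disconnection that removes a ring, a skeletal bond and both stereocentres at once, and it leads back to diazo ketone 12, in which C2 is still an ether CH2 of ring A. The forward step must choose one of two enantiotopic hydrogens and must prefer C–H insertion over attack of O1 on the carbene.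

**12 from 11.** The diazo group is placed on the methylene of deoxybenzoin 11 by Regitz diazo transfer. The methylene is flanked by a ketone and an aryl ring and is acidic enough for an amidine base.

**11 from 8 and 10.** The bond from C3 to ring D is cut. It is the interflavonoid bond, so this is the convergent point: the enolate of methyl ketone 10 is arylated by bromoflavone 8 under palladium catalysis. A Friedel–Crafts acylation forming the C4–C4a bond was set aside, because the Lewis acid would strip the benzyl ethers of the flavone half and would leave three free ring A hydroxyls beside an acidic methylene.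

**10 from 1 and 9.** Three O–CH2 bonds are cut. All three ring A oxygens of 1 receive the same 4-benzyloxybenzyl group, so three equivalents of chloride 9 are consumed and no regiochemistry arises. One ortho group later becomes C2 and ring B, and the other two protect the C5 and C7 oxygens.

**8 from 7, 6, 5, then 2 and 4.** The pyranone is opened at O1–C2 and the C2=C3 double bond, giving chalcone 5, which comes from acetophenone 2 and aldehyde 4 by aldol condensation. The ring D oxygen needs a base-stable acetal (in 4, 5 and 6) for the condensation and is changed to the silyl ether at the flavone stage (7 to 8), before any acid-sensitive ring A ether is present. Compound 2 comes from 1 and compound 4 from 3, each by one protection.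

## Alternatives that were turned down

Alternative 1: β-lactone as acyl donor.
- Disconnection: C2–C3 plus a temporary bond from the C2 oxygen to C4.
- Forward key step: a ring D aryl ketene, generated in situ from its acid chloride, and 4-(benzyloxy)benzaldehyde A2 combine in a [2+2] cycloaddition under O-trimethylsilylquinine, LiClO4 and iPr2NEt to give cis-β-lactone A1.
- For: C2 is set by a well-understood alkaloid-catalysed cycloaddition with a simple aldehyde; no diazo compound is needed; the ring D oxygen can stay a benzyl ether, so one hydrogenolysis finishes the synthesis. On protecting-group economy and on confidence in the sense of induction it is stronger than the chosen route.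
- Against: monosubstituted aryl ketenes dimerise readily. A1 has a 4-alkoxyphenyl group on its oxygen-bearing carbon, so it can ionise at C2–O (losing the C2 configuration) or lose CO2 to a stilbene. After the key step, C4 must still be bonded to C4a of a hindered ring A nucleophile and the oxygen on C2 joined to C8a, through a β-hydroxy ketone prone to retro-aldol cleavage and dehydration.
- Comparison: two skeletal bonds remain after its key step; the chosen route forms the last skeletal bond and ring C in the key step and is followed only by epimerisation and deprotection.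

Alternative 2: carbene-catalysed acyl anion onto a quinone methide.
- Disconnection: C3–C4.
- Forward key step: CsF unmasks an ortho-quinone methide at C3 of ring D by desilylation and loss of acetate, and a triazolium-derived N-heterocyclic carbene turns a ring A aldehyde into an acyl anion equivalent that adds to C3, closing ring C to give A3.
- For: it is free of metals and diazo compounds, and A3 is already 2,3-trans. The ring D ortho oxygen, which needs special masking in the chosen route, is here the trigger of the reaction. On both points it is stronger.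
- Against: C2 is not made in the key step. It must be built beforehand as an enantiopure secondary benzylic aryl ether next to the acetoxy-bearing carbon, a stereodefined 1,2-diaryl-1,2-dioxygenated unit whose second centre is then erased. The quinone methide has the activated C2–H in the β position and can tautomerise to an enol ether, destroying C2. The ring A aldehyde is flanked by two oxygens, electron-rich and hindered, which slows formation of the Breslow intermediate. Five methoxymethyl ethers must then be removed with acid next to the acid-sensitive C2–O1 bond and the ring D hydroxyl–ketone pair.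
- Comparison: it is longer, and it needs a pre-formed stereocentre; the chosen route creates C2 catalytically from a prochiral CH2 group.

Alternative 3: carbene carbon inserted into a benzofuranone.
- Disconnection: C2–C3 and C3–C4 together.
- Forward key step: Rh2(S-PTAD)4 transfers a ring D aryl carbene to the C2=C4 enol-silane bond of a 3-silyloxy-2-arylbenzofuran. In the same flask, methanolysis, CeCl3 photocatalysis and a thiol cleave the temporary C2–C4 bond by alkoxy-radical β-scission and hydrogen-atom transfer to C2, giving A4.
- For: it is highly convergent from two simple halves, and the carbene has no neighbouring ether oxygen, so the oxonium-ylide problem of the chosen route does not exist. On that chemoselectivity point it is stronger.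
- Against: the carbene is a donor-only aryl carbene from an unstable aryldiazomethane, and the alkene is tetrasubstituted and hindered. More seriously, C2 passes through a planar radical, so its configuration is only relayed from C3 by the diastereoselectivity of hydrogen-atom transfer. C3 is the centre that is equilibrated afterwards, so any leakage in that relay becomes loss of enantiopurity. The β-scission must also choose C4–C2 over C4–C3, both benzylic, and three catalytic manifolds share one flask.
- Comparison: the chosen route sets C2 in a concerted insertion with retention, independent of C3.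

Key step: step 10

Assumption: Rh2(S-PTTL)4 is taken to deliver the 2R configuration in step 10; if the sense of induction proves opposite, the mirror-image catalyst Rh2(R-PTTL)4 would be used under the same conditions.

## Route

Step 1
Reactants: 1 2',4',6'-trihydroxyacetophenone
Product: 2 1-[2,4-bis(benzyloxy)-6-hydroxyphenyl]ethanone
Conditions: BnBr (2.1 equiv), K2CO3, DMF, rt
Reagents that add atoms: benzyl bromide, BrCc1ccccc1
Why: Williamson etherification; the hydroxyl that stays hydrogen-bonded to the acetyl carbonyl is much less nucleophilic, so alkylation should stop at the bis-ether and leave the phenol needed for the pyranone oxygen.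

Step 2
Reactants: 3 3-bromo-4-hydroxybenzaldehyde
Product: 4 3-bromo-4-(methoxymethoxy)benzaldehyde
Conditions: MOMCl, iPr2NEt, CH2Cl2, 0 °C → rt
Reagents that add atoms: chloromethyl methyl ether, COCCl
Why: Acetal protection of the phenol; a free phenoxide would deactivate the aldehyde in the next step, and this acetal is stable to KOH yet leaves under acid that spares benzyl ethers and the aryl bromide.

Step 3
Reactants: 2 1-[2,4-bis(benzyloxy)-6-hydroxyphenyl]ethanone; 4 3-bromo-4-(methoxymethoxy)benzaldehyde
Product: 5 (E)-1-[2,4-bis(benzyloxy)-6-hydroxyphenyl]-3-[3-bromo-4-(methoxymethoxy)phenyl]prop-2-en-1-one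
Conditions: KOH (50 % aq.), EtOH, rt
Reagents that add atoms: none
Why: Claisen–Schmidt condensation; the enolate of 2 adds to the non-enolisable aldehyde 4 and E1cB dehydration gives the conjugated E-enone.

Step 4
Reactants: 5 (E)-1-[2,4-bis(benzyloxy)-6-hydroxyphenyl]-3-[3-bromo-4-(methoxymethoxy)phenyl]prop-2-en-1-one
Product: 6 5,7-bis(benzyloxy)-2-[3-bromo-4-(methoxymethoxy)phenyl]-4H-chromen-4-one
Conditions: I2 (0.1 equiv), DMSO, 130 °C
Reagents that add atoms: none
Why: Iodine-catalysed oxidative cyclisation of a 2'-hydroxychalcone (oxa-Michael addition, α-iodination, loss of HI, DMSO reoxidising iodide) should give the flavone; any partial loss of the acetal here is harmless because step 5 removes it anyway.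

Step 5
Reactants: 6 5,7-bis(benzyloxy)-2-[3-bromo-4-(methoxymethoxy)phenyl]-4H-chromen-4-one
Product: 7 5,7-bis(benzyloxy)-2-(3-bromo-4-hydroxyphenyl)-4H-chromen-4-one
Conditions: 3 M HCl, MeOH/THF, 55 °C
Reagents that add atoms: none
Why: Acid-catalysed acetal exchange with methanol frees the ring D phenol; benzyl ethers, the aryl bromide and the flavone are inert to dilute methanolic acid.

Step 6
Reactants: 7 5,7-bis(benzyloxy)-2-(3-bromo-4-hydroxyphenyl)-4H-chromen-4-one
Product: 8 5,7-bis(benzyloxy)-2-[3-bromo-4-(triisopropylsilyloxy)phenyl]-4H-chromen-4-one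
Conditions: TIPSCl, imidazole, DMF, rt
Reagents that add atoms: triisopropylsilyl chloride, CC(C)[Si](Cl)(C(C)C)C(C)C
Why: Silylation of an acidic ortho-bromophenol; the triisopropylsilyl ether gives the later C3 carbene no C–H bond within a five-membered transition state, withstands K3PO4 and DBU, and is removable with buffered fluoride.

Step 7
Reactants: 1 2',4',6'-trihydroxyacetophenone; 9 4-(benzyloxy)benzyl chloride (three equivalents are incorporated)
Product: 10 1-[2,4,6-tris(4-benzyloxybenzyloxy)phenyl]ethanone
Conditions: 9 (3.6 equiv), K2CO3 (5 equiv), Bu4NI (cat.), DMF, 70 °C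
Reagents that add atoms: 4-(benzyloxy)benzyl chloride (second equivalent of 9), ClCc1ccc(OCc2ccccc2)cc1; 4-(benzyloxy)benzyl chloride (third equivalent of 9), ClCc1ccc(OCc2ccccc2)cc1
Why: Threefold Williamson etherification in which each of the three phenoxide oxygens of 1 displaces chloride from one molecule of 9; excess halide, iodide catalysis and heat force the chelated ortho hydroxyls to react, while the acetyl methyl is not enolised by K2CO3. One ortho 4-benzyloxybenzyl group later supplies C2 and ring B.

Step 8
Reactants: 8 5,7-bis(benzyloxy)-2-[3-bromo-4-(triisopropylsilyloxy)phenyl]-4H-chromen-4-one; 10 1-[2,4,6-tris(4-benzyloxybenzyloxy)phenyl]ethanone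
Product: 11 2-[5-(5,7-bis(benzyloxy)-4-oxo-4H-chromen-2-yl)-2-(triisopropylsilyloxy)phenyl]-1-[2,4,6-tris(4-benzyloxybenzyloxy)phenyl]ethanone
Conditions: Pd2(dba)3 (2.5 mol %), Xantphos (6 mol %), K3PO4 (2.5 equiv), toluene, 90 °C
Reagents that add atoms: none
Why: Palladium-catalysed α-arylation of a methyl ketone enolate: zerovalent palladium adds to the C–Br bond of 8, the potassium enolate of 10 displaces bromide, and reductive elimination forms the C3–ring D bond. K3PO4 is mild enough for the pyranone and the silyl ether, and the hindered product should not arylate a second time.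

Step 9
Reactants: 11 2-[5-(5,7-bis(benzyloxy)-4-oxo-4H-chromen-2-yl)-2-(triisopropylsilyloxy)phenyl]-1-[2,4,6-tris(4-benzyloxybenzyloxy)phenyl]ethanone
Product: 12 2-diazo-2-[5-(5,7-bis(benzyloxy)-4-oxo-4H-chromen-2-yl)-2-(triisopropylsilyloxy)phenyl]-1-[2,4,6-tris(4-benzyloxybenzyloxy)phenyl]ethanone
Conditions: p-ABSA (1.5 equiv), DBU (2 equiv), MeCN/CH2Cl2, 0 °C → rt, dark
Reagents that add atoms: 4-acetamidobenzenesulfonyl azide, CC(=O)Nc1ccc(cc1)S(=O)(=O)N=[N+]=[N-]
Why: Regitz diazo transfer; the methylene between ketone and aryl ring is deprotonated by DBU, the enolate attacks the terminal nitrogen of the sulfonyl azide, and the triazene collapses to the aryl(aroyl)diazomethane and the sulfonamide.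

Step 10
Reactants: 12 2-diazo-2-[5-(5,7-bis(benzyloxy)-4-oxo-4H-chromen-2-yl)-2-(triisopropylsilyloxy)phenyl]-1-[2,4,6-tris(4-benzyloxybenzyloxy)phenyl]ethanone
Product: 13 (2R,3R)-5,7-bis(4-benzyloxybenzyloxy)-2-(4-benzyloxyphenyl)-3-[5-(5,7-bis(benzyloxy)-4-oxo-4H-chromen-2-yl)-2-(triisopropylsilyloxy)phenyl]chroman-4-one (2,3-cis)
Conditions: Rh2(S-PTTL)4 [dirhodium tetrakis(N-phthaloyl-(S)-tert-leucinate)] (2 mol %), toluene, 4 Å MS, 0 °C → rt, slow addition of 12
Reagents that add atoms: none
Why: The dirhodium tetracarboxylate (two divalent rhodium centres) attacks the diazo carbon of 12 and N2 leaves, giving a donor/acceptor carbene at C3 with ring D as donor and the C4 ketone as acceptor. The carbene carbon inserts into a benzylic C–H bond of an ortho 4-benzyloxybenzyl ether in a concerted, asynchronous, hydride-transfer-like step; the closest known reaction type is the enantioselective intramolecular C–H insertion of dirhodium carbenes next to ether oxygen, which converts 2-alkoxyaryl diazo ketones into chromanones and 2-benzyloxyaryl diazoacetates into cis-2-aryl-dihydrobenzofurans. Ring C (O1, C2, C3, C4, C4a, C8a) closes by formation of the C2–C3 bond through a six-membered transition state (a 1,6-insertion), with C4, C4a, C8a and O1 as the tether. C2 is set by the catalyst: the two ortho ethers are interchanged by rotation about the C4–C4a bond and are equivalent, so the only choice is between the two enantiotopic hydrogens of one OCH2 group, which the pocket formed by the four N-phthaloyl-tert-leucinate ligands makes, and insertion proceeds with retention at carbon. C3 is set in the same event, with the aryl groups on C2 and C3 expected cis as in related insertions, but this centre is left for thermodynamic correction in step 11. The step needs chemoselectivity for C–H insertion over attack of O1 on the carbene (five-membered oxonium ylide, then 1,2-shift) and over Wolff rearrangement; in its favour, the C–H bond is doubly activated by O1 and the 4-alkoxyphenyl ring, O1 is a weakly basic aryl ether oxygen, the donor aryl group tempers the carbene, and a non-polar solvent disfavours the charge-separated ylide. It also needs site selectivity: the silyl ether on the ring D oxygen offers no C–H bond in a five-membered transition state, the para ether and the flavone benzyl ethers are out of reach, and slow addition suppresses bimolecular carbene reactions.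

Step 11
Reactants: 13 (2R,3R)-cis flavanone from step 10
Product: 14 (2R,3S)-5,7-bis(4-benzyloxybenzyloxy)-2-(4-benzyloxyphenyl)-3-[5-(5,7-bis(benzyloxy)-4-oxo-4H-chromen-2-yl)-2-(triisopropylsilyloxy)phenyl]chroman-4-one (2,3-trans)
Conditions: Et3N (0.5 equiv), CH2Cl2, rt
Reagents that add atoms: none
Why: Amine-mediated epimerisation through the enol or enolate of the α-aryl ketone; the trans isomer with both aryl groups equatorial is the thermodynamic one, so C3 (S) is set under equilibrium control. C2 has no acidic hydrogen and stays intact as long as the weak base in an aprotic solvent does not drive β-elimination of the O1 phenoxide.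

Step 12
Reactants: 14 (2R,3S)-trans flavanone from step 11
Product: 15 (2R,3S)-5,7-bis(4-benzyloxybenzyloxy)-2-(4-benzyloxyphenyl)-3-[5-(5,7-bis(benzyloxy)-4-oxo-4H-chromen-2-yl)-2-hydroxyphenyl]chroman-4-one
Conditions: Bu4NF (1.2 equiv), AcOH (1.5 equiv), THF, 0 °C
Reagents that add atoms: none
Why: Fluoride cleavage of an aryl silyl ether, driven by the Si–F bond; the acetic acid buffer protonates the phenoxide at once, so the flavanone is not exposed to a strong base.

Step 13
Reactants: 15 (2R,3S)-phenol from step 12
Product: 16 (2R,3S)-5,7-dihydroxy-2-(4-hydroxyphenyl)-3-[5-(5,7-dihydroxy-4-oxo-4H-chromen-2-yl)-2-hydroxyphenyl]chroman-4-one (target)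
Conditions: H2 (1 atm), 10 % Pd/C, THF/MeOH, rt
Reagents that add atoms: none
Why: Catalytic hydrogenolysis of three benzyl ethers and two 4-benzyloxybenzyl ethers (seven benzylic C–O bonds) under neutral conditions; the primary benzylic ethers should cleave well before the hindered, ring-bound secondary C2–O1 bond, and the stereocentres are not touched.

## Compound list

1 | 2',4',6'-trihydroxyacetophenone | CC(=O)c1c(O)cc(O)cc1O | starting material
2 | 1-[2,4-bis(benzyloxy)-6-hydroxyphenyl]ethanone | CC(=O)c1c(O)cc(OCc2ccccc2)cc1OCc1ccccc1 | intermediate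
3 | 3-bromo-4-hydroxybenzaldehyde | O=Cc1ccc(O)c(Br)c1 | starting material
4 | 3-bromo-4-(methoxymethoxy)benzaldehyde | O=Cc1ccc(OCOC)c(Br)c1 | intermediate
5 | (E)-1-[2,4-bis(benzyloxy)-6-hydroxyphenyl]-3-[3-bromo-4-(methoxymethoxy)phenyl]prop-2-en-1-one | O=C(/C=C/c1ccc(OCOC)c(Br)c1)c1c(O)cc(OCc2ccccc2)cc1OCc1ccccc1 | intermediate
6 | 5,7-bis(benzyloxy)-2-[3-bromo-4-(methoxymethoxy)phenyl]-4H-chromen-4-one | O=c1cc(-c2ccc(OCOC)c(Br)c2)oc2cc(OCc3ccccc3)cc(OCc3ccccc3)c12 | intermediate
7 | 5,7-bis(benzyloxy)-2-(3-bromo-4-hydroxyphenyl)-4H-chromen-4-one | O=c1cc(-c2ccc(O)c(Br)c2)oc2cc(OCc3ccccc3)cc(OCc3ccccc3)c12 | intermediate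
8 | 5,7-bis(benzyloxy)-2-[3-bromo-4-(triisopropylsilyloxy)phenyl]-4H-chromen-4-one | O=c1cc(-c2ccc(O[Si](C(C)C)(C(C)C)C(C)C)c(Br)c2)oc2cc(OCc3ccccc3)cc(OCc3ccccc3)c12 | intermediate
9 | 4-(benzyloxy)benzyl chloride | ClCc1ccc(OCc2ccccc2)cc1 | starting material
10 | 1-[2,4,6-tris(4-benzyloxybenzyloxy)phenyl]ethanone | CC(=O)c1c(OCc2ccc(OCc3ccccc3)cc2)cc(OCc2ccc(OCc3ccccc3)cc2)cc1OCc1ccc(OCc2ccccc2)cc1 | intermediate
11 | 2-[5-(5,7-bis(benzyloxy)-4-oxo-4H-chromen-2-yl)-2-(triisopropylsilyloxy)phenyl]-1-[2,4,6-tris(4-benzyloxybenzyloxy)phenyl]ethanone | O=C(Cc1cc(-c2cc(=O)c3c(OCc4ccccc4)cc(OCc4ccccc4)cc3o2)ccc1O[Si](C(C)C)(C(C)C)C(C)C)c1c(OCc2ccc(OCc3ccccc3)cc2)cc(OCc2ccc(OCc3ccccc3)cc2)cc1OCc1ccc(OCc2ccccc2)cc1 | intermediate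
12 | 2-diazo-2-[5-(5,7-bis(benzyloxy)-4-oxo-4H-chromen-2-yl)-2-(triisopropylsilyloxy)phenyl]-1-[2,4,6-tris(4-benzyloxybenzyloxy)phenyl]ethanone | O=C(C(=[N+]=[N-])c1cc(-c2cc(=O)c3c(OCc4ccccc4)cc(OCc4ccccc4)cc3o2)ccc1O[Si](C(C)C)(C(C)C)C(C)C)c1c(OCc2ccc(OCc3ccccc3)cc2)cc(OCc2ccc(OCc3ccccc3)cc2)cc1OCc1ccc(OCc2ccccc2)cc1 | intermediate
13 | (2R,3R)-5,7-bis(4-benzyloxybenzyloxy)-2-(4-benzyloxyphenyl)-3-[5-(5,7-bis(benzyloxy)-4-oxo-4H-chromen-2-yl)-2-(triisopropylsilyloxy)phenyl]chroman-4-one (cis) | O=C1c2c(OCc3ccc(OCc4ccccc4)cc3)cc(OCc3ccc(OCc4ccccc4)cc3)cc2O[C@@H](c2ccc(OCc3ccccc3)cc2)[C@H]1c1cc(-c2cc(=O)c3c(OCc4ccccc4)cc(OCc4ccccc4)cc3o2)ccc1O[Si](C(C)C)(C(C)C)C(C)C | intermediate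
14 | (2R,3S)-5,7-bis(4-benzyloxybenzyloxy)-2-(4-benzyloxyphenyl)-3-[5-(5,7-bis(benzyloxy)-4-oxo-4H-chromen-2-yl)-2-(triisopropylsilyloxy)phenyl]chroman-4-one (trans) | O=C1c2c(OCc3ccc(OCc4ccccc4)cc3)cc(OCc3ccc(OCc4ccccc4)cc3)cc2O[C@@H](c2ccc(OCc3ccccc3)cc2)[C@@H]1c1cc(-c2cc(=O)c3c(OCc4ccccc4)cc(OCc4ccccc4)cc3o2)ccc1O[Si](C(C)C)(C(C)C)C(C)C | intermediate
15 | (2R,3S)-5,7-bis(4-benzyloxybenzyloxy)-2-(4-benzyloxyphenyl)-3-[5-(5,7-bis(benzyloxy)-4-oxo-4H-chromen-2-yl)-2-hydroxyphenyl]chroman-4-one | O=C1c2c(OCc3ccc(OCc4ccccc4)cc3)cc(OCc3ccc(OCc4ccccc4)cc3)cc2O[C@@H](c2ccc(OCc3ccccc3)cc2)[C@@H]1c1cc(-c2cc(=O)c3c(OCc4ccccc4)cc(OCc4ccccc4)cc3o2)ccc1O | intermediate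
16 | (2R,3S)-5,7-dihydroxy-2-(4-hydroxyphenyl)-3-[5-(5,7-dihydroxy-4-oxo-4H-chromen-2-yl)-2-hydroxyphenyl]chroman-4-one | O=C1c2c(O)cc(O)cc2O[C@@H](c2ccc(O)cc2)[C@@H]1c1cc(-c2cc(=O)c3c(O)cc(O)cc3o2)ccc1O | target

## Step count and risks

Total: 13 steps. Longest linear sequence: 11 steps (steps 1, 3, 4, 5, 6, 8, 9, 10, 11, 12, 13, counted from 1).

**Step 10 (key step).** The most likely failure is capture of the carbene by the lone pair of O1, giving a five-membered oxonium ylide that rearranges by 1,2-shift of the electron-rich benzyl group in competition with C–H insertion. The second is poor discrimination between the enantiotopic hydrogens, because the substrate is far larger than those for which the catalyst pocket is known to work. The fallback leaves carbene chemistry and sets out from 11. MgBr2·OEt2 in toluene/Et2O should remove one 4-benzyloxybenzyl group ortho to the ketone under chelation control, giving 1-[2-hydroxy-4,6-bis(4-benzyloxybenzyloxy)phenyl]-2-[ring D aryl]ethanone F1. Condensation of F1 with 4-(benzyloxy)benzaldehyde A2 (piperidine, toluene, 4 Å MS, 80 °C) should pass through the α-aryl-2'-hydroxychalcone F2, which closes by oxa-Michael addition to the racemic 2,3-trans flavanone. Preparative chromatography on a chiral stationary phase would separate 14 from its mirror image, the (2S,3R)-flavanone F3, and the route is rejoined at 14.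

**Step 8.** The ortho triisopropylsilyloxy group may slow oxidative addition and reductive elimination, and prolonged heating with base may lead to desilylation or opening of the pyranone. The fallback sets out from 10 and replaces the base-generated enolate by a preformed neutral one. LiN(SiMe3)2 and Me3SiCl at −78 °C give the trimethylsilyl enol ether F4, which is coupled with 8 under Pd(OAc)2, P(t-Bu)3 and Bu3SnF in toluene (arylation through the tin enolate formed in the flask), returning to 11.

**Step 11.** If the enolate is long-lived, β-elimination of the O1 phenoxide and re-closure would erode the configuration at C2. The fallback avoids base altogether and sets out from 13. Buffered Bu4NF/AcOH gives the 2,3-cis phenol F5, hydrogenolysis as in step 13 gives the 2,3-cis hexaphenol F6, and warming F6 in methanol containing acetic acid equilibrates C3 through the neutral enol to the trans isomer, returning at 16.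

**Step 13.** Hydrogenolysis may run on into the ring-bound C2–O1 benzylic bond, or saturate the C2=C3 bond of the flavone, before all seven protecting-group bonds are cleaved. The fallback sets out from 15 and uses Lewis-acid cleavage instead of hydrogen: BCl3 with pentamethylbenzene as cation scavenger in CH2Cl2 at −78 °C, then methanol quench, returning at 16. No new intermediate arises (F0).

## Further compounds

F1 | step 10 | 2-[5-(5,7-bis(benzyloxy)-4-oxo-4H-chromen-2-yl)-2-(triisopropylsilyloxy)phenyl]-1-[2-hydroxy-4,6-bis(4-benzyloxybenzyloxy)phenyl]ethanone | O=C(Cc1cc(-c2cc(=O)c3c(OCc4ccccc4)cc(OCc4ccccc4)cc3o2)ccc1O[Si](C(C)C)(C(C)C)C(C)C)c1c(O)cc(OCc2ccc(OCc3ccccc3)cc2)cc1OCc1ccc(OCc2ccccc2)cc1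
F2 | step 10 | 3-(4-benzyloxyphenyl)-2-[5-(5,7-bis(benzyloxy)-4-oxo-4H-chromen-2-yl)-2-(triisopropylsilyloxy)phenyl]-1-[2-hydroxy-4,6-bis(4-benzyloxybenzyloxy)phenyl]prop-2-en-1-one (alkene geometry not controlled) | O=C(C(=Cc1ccc(OCc2ccccc2)cc1)c1cc(-c2cc(=O)c3c(OCc4ccccc4)cc(OCc4ccccc4)cc3o2)ccc1O[Si](C(C)C)(C(C)C)C(C)C)c1c(O)cc(OCc2ccc(OCc3ccccc3)cc2)cc1OCc1ccc(OCc2ccccc2)cc1
F3 | step 10 | (2S,3R)-5,7-bis(4-benzyloxybenzyloxy)-2-(4-benzyloxyphenyl)-3-[5-(5,7-bis(benzyloxy)-4-oxo-4H-chromen-2-yl)-2-(triisopropylsilyloxy)phenyl]chroman-4-one (mirror image of 14) | O=C1c2c(OCc3ccc(OCc4ccccc4)cc3)cc(OCc3ccc(OCc4ccccc4)cc3)cc2O[C@H](c2ccc(OCc3ccccc3)cc2)[C@H]1c1cc(-c2cc(=O)c3c(OCc4ccccc4)cc(OCc4ccccc4)cc3o2)ccc1O[Si](C(C)C)(C(C)C)C(C)C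
F4 | step 8 | trimethyl{1-[2,4,6-tris(4-benzyloxybenzyloxy)phenyl]ethenyloxy}silane | C=C(O[Si](C)(C)C)c1c(OCc2ccc(OCc3ccccc3)cc2)cc(OCc2ccc(OCc3ccccc3)cc2)cc1OCc1ccc(OCc2ccccc2)cc1
F5 | step 11 | (2R,3R)-5,7-bis(4-benzyloxybenzyloxy)-2-(4-benzyloxyphenyl)-3-[5-(5,7-bis(benzyloxy)-4-oxo-4H-chromen-2-yl)-2-hydroxyphenyl]chroman-4-one (cis) | O=C1c2c(OCc3ccc(OCc4ccccc4)cc3)cc(OCc3ccc(OCc4ccccc4)cc3)cc2O[C@@H](c2ccc(OCc3ccccc3)cc2)[C@H]1c1cc(-c2cc(=O)c3c(OCc4ccccc4)cc(OCc4ccccc4)cc3o2)ccc1O
F6 | step 11 | (2R,3R)-5,7-dihydroxy-2-(4-hydroxyphenyl)-3-[5-(5,7-dihydroxy-4-oxo-4H-chromen-2-yl)-2-hydroxyphenyl]chroman-4-one (cis) | O=C1c2c(O)cc(O)cc2O[C@@H](c2ccc(O)cc2)[C@H]1c1cc(-c2cc(=O)c3c(O)cc(O)cc3o2)ccc1O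
F0 | step 13 | none | none
A1 | alternative 1 | cis-4-(4-benzyloxyphenyl)-3-[2-(benzyloxy)-5-(5,7-bis(benzyloxy)-4-oxo-4H-chromen-2-yl)phenyl]oxetan-2-one | O=C1O[C@@H](c2ccc(OCc3ccccc3)cc2)[C@H]1c1cc(-c2cc(=O)c3c(OCc4ccccc4)cc(OCc4ccccc4)cc3o2)ccc1OCc1ccccc1
A2 | alternative 1 | 4-(benzyloxy)benzaldehyde | O=Cc1ccc(OCc2ccccc2)cc1
A3 | alternative 2 | (2R,3S)-5,7-bis(methoxymethoxy)-2-[4-(methoxymethoxy)phenyl]-3-[5-(5,7-bis(methoxymethoxy)-4-oxo-4H-chromen-2-yl)-2-hydroxyphenyl]chroman-4-one | O=C1c2c(OCOC)cc(OCOC)cc2O[C@@H](c2ccc(OCOC)cc2)[C@@H]1c1cc(-c2cc(=O)c3c(OCOC)cc(OCOC)cc3o2)ccc1O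
A4 | alternative 3 | (2R,3R)-5,7-bis(benzyloxy)-2-(4-benzyloxyphenyl)-3-[5-(5,7-bis(benzyloxy)-4-oxo-4H-chromen-2-yl)-2-(triisopropylsilyloxy)phenyl]chroman-4-one (cis) | O=C1c2c(OCc3ccccc3)cc(OCc3ccccc3)cc2O[C@@H](c2ccc(OCc3ccccc3)cc2)[C@H]1c1cc(-c2cc(=O)c3c(OCc4ccccc4)cc(OCc4ccccc4)cc3o2)ccc1O[Si](C(C)C)(C(C)C)C(C)C
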